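In the target the cyclobutane (C2, C3, C8, C7) is spanned twice. C4–C5–C6 ties the diagonal C3/C7 on one face. C9–C10–C11–C1 ties the diagonal C8/C2 on the other face, completing the cycloheptane and bearing oxygen at C9 and C11. Everything rests on cutting C8–C9 and C1–C2. In the forward sense a Lewis acid joins Danishefsky's diene to the strained central C2–C8 bond of a bicyclobutane ester. That one operation makes both bonds, unveils the cyclobutane, closes the seven-membered ring and fixes C2 and C8. The precursor is an enantiopure tricyclo[4.1.0.0(2,7)]heptane-1-carboxylate whose wing-tying chain carries a C4 silyl ether and the C6 methyl group, both turned toward C2.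

Key step: step 9

**Conventions.** Ring carbons C1–C11 follow the order of the target SMILES. C12 is the carbon on C8, C13 the methyl on C6, C14 the methyl on C1, and C15 the oxymethylene on C1. "C3 side" and "C7 side" name the two faces of the seven-membered ring. In the target, C15 and the C9 oxygen lie on the C3 side; C14 and the C11 oxygen lie on the C7 side.

**Assumption.** In steps 1, 12 and 13 the ligand antipode named is the one expected from its behaviour with simple cyclic enones and enol silanes. If the sense of induction is reversed on these substrates, the mirror-image ligand is used.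

**Design notes.**
- **C6 configuration.** With C8 on one face of the cyclohexene and the methyl group on the other, C6 of the bicyclobutane belongs to the (S)-5-methylcyclohex-2-enone series.
  - The (R) series, which natural (R)-pulegone provides, would put the methyl group on the ester side. After an anti-selective C–C bond formation it would instead give the mirror-image core.
  - C6 is therefore set by catalytic asymmetric conjugate addition.
- **C8 attachment.** C8 is attached by stereospecific allylic alkylation, not by deconjugative α-alkylation of a dienolate. The latter would reconjugate or over-alkylate and has only weak 1,4-induction.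
- **Silyl group.** TIPS is used as the C4 silyl group because it must outlast the Lewis acid and help to close the concave approach to C2.
- **Catalyst control at C1 and C9.** A local mirror plane runs through C8, C2 and the four-carbon bridge, so the core gives no facial bias at C1 or C9. These two centres are placed under catalyst control, and C11 is then relayed from them.

**Step 1**
Reactants: 1 4,4-dimethoxycyclohexa-2,5-dien-1-one
Product: 2 (R)-4,4-dimethoxy-5-methylcyclohex-2-en-1-one
Conditions: Me2Zn (1.2 equiv), Cu(OTf)2 (2 mol %), ligand A (4 mol %; (S)-binaphthol-derived N,N-bis[(R)-1-phenylethyl]phosphoramidite), toluene, −25 °C; aq NH4Cl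
Reagents that add atoms: dimethylzinc, C[Zn]C
Why: Copper-catalysed enantioselective conjugate addition of a dialkylzinc: the chiral phosphoramidite–copper complex picks one of the two enantiotopic faces of either enone unit of the prochiral quinone monoketal, which sets C6, the stereocentre from which all ring stereochemistry up to the key step is relayed.

**Step 2**
Reactants: 2 (R)-4,4-dimethoxy-5-methylcyclohex-2-en-1-one
Product: 3 (1S,5R)-4,4-dimethoxy-5-methylcyclohex-2-en-1-ol
Conditions: NaBH4, CeCl3·7H2O, MeOH, −78 to 0 °C
Reagents that add atoms: none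
Why: Luche 1,2-reduction: axial hydride attack on the half-chair that keeps the methyl group equatorial should give the equatorial alcohol, so that the new C4 carbinol is cis to the C6 methyl group, while the dimethyl ketal is inert in methanol.

**Step 3**
Reactants: 3 (1S,5R)-4,4-dimethoxy-5-methylcyclohex-2-en-1-ol
Product: 5 (4S,6R)-6-methyl-4-(triisopropylsilyloxy)cyclohex-2-en-1-one, via silyl ether ketal 4 (not isolated)
Conditions: TIPSCl, imidazole, DMF, 40 °C; then 1 M aq HCl, THF, 0 °C
Reagents that add atoms: chlorotriisopropylsilane, CC(C)[Si](Cl)(C(C)C)C(C)C; water, O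
Why: Routine silylation followed by mild acid hydrolysis of the allylic ketal creates no stereocentre, TIPS being chosen because it must outlast the Lewis acid of step 9 and screen C2 there, and C6, now α to the ketone, already holds the more stable cis-4,6 arrangement.

**Step 4**
Reactants: 5 (4S,6R)-6-methyl-4-(triisopropylsilyloxy)cyclohex-2-en-1-one
Product: 6 (1S,4S,6R)-6-methyl-4-(triisopropylsilyloxy)cyclohex-2-en-1-ol
Conditions: NaBH4, CeCl3·7H2O, MeOH, −78 °C
Reagents that add atoms: none
Why: Luche reduction again by axial attack, giving the all-equatorial alcohol in which the new C7 carbinol is trans to the neighbouring methyl group and trans (1,4) to the silyl ether.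

**Step 5**
Reactants: 6 (1S,4S,6R)-6-methyl-4-(triisopropylsilyloxy)cyclohex-2-en-1-ol
Product: 7 methyl carbonate of 6
Conditions: ClCO2Me, pyridine, DMAP (cat.), CH2Cl2, 0 °C
Reagents that add atoms: methyl chloroformate, COC(=O)Cl
Why: Plain O-acylation with a chloroformate turns the alcohol into a leaving group that ionises under neutral conditions and frees its own base in step 6; no stereocentre is touched.

**Step 6**
Reactants: 7 methyl carbonate of 6; 8 methyl acetoacetate
Product: 9 methyl 2-acetyl-2-[6-methyl-4-(triisopropylsilyloxy)cyclohex-2-en-1-yl]acetate (side chain on C7, trans to CH3 and to OTIPS; both C8 epimers)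
Conditions: Pd2(dba)3·CHCl3 (2.5 mol %), dppe (6 mol %), THF, 50 °C
Reagents that add atoms: none
Why: Tsuji–Trost allylic alkylation with a soft nucleophile runs by double inversion, so that C8 is attached with net retention on the face that held the carbonate, anti to methyl and silyl ether; attack distal to the C–O bond (at C7) is expected, the other allyl terminus (C3) would lead after steps 7 and 8 to the same bicyclobutane, and the C8 epimers converge in step 7.

**Step 7**
Reactants: 9 β-keto ester
Product: 10 methyl 2-diazo-2-[6-methyl-4-(triisopropylsilyloxy)cyclohex-2-en-1-yl]acetate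
Conditions: 4-acetamidobenzenesulfonyl azide, DBU, MeCN, 0 °C to rt
Reagents that add atoms: 4-acetamidobenzenesulfonyl azide, CC(=O)Nc1ccc(cc1)S(=O)(=O)N=[N+]=[N-]
Why: Regitz diazo transfer with loss of the acetyl group (deacylative variant), the standard entry to α-alkyl-α-diazo esters, removes the stereocentre at C8 and leaves C7 untouched.

**Step 8**
Reactants: 10 diazo ester
Product: 11 methyl 5-methyl-3-(triisopropylsilyloxy)tricyclo[4.1.0.0(2,7)]heptane-1-carboxylate (ester on C8, H on C2; OTIPS and CH3 both on the C2 side of the chain)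
Conditions: Rh2(O2CCPh3)4 (1 mol %), toluene, −78 °C, slow addition of 10, then to rt
Reagents that add atoms: none
Why: Intramolecular cyclopropanation of an α-allyl-α-diazo ester by a rhodium carbenoid, the known route to bicyclobutane-1-carboxylates: the one-atom tether lets the carbene reach the C2=C3 bond only on the face that bears it, which sets C8, C2 and C3 from C7, and the bulky triphenylacetate ligands at low temperature hold back the competing 1,2-hydride shift.

**Step 9**
Reactants: 11 bicyclobutane ester; 12 Danishefsky's diene, (E)-1-methoxy-3-(trimethylsilyloxy)buta-1,3-diene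
Product: 14 tricyclic cycloheptenone (C8 CO2Me, C4 OTIPS, C6 H/CH3, C9=C10–C11=O, C1H2), via methoxy silyl enol ether cycloadduct 13 (not isolated)
Conditions: Sc(OTf)3 (10 mol %), 12 (2.5 equiv, slow addition), 4 Å MS, CH2Cl2, −40 to 0 °C; then 0.1 M HCl, THF, 0 °C
Reagents that add atoms: none
Why: Proposed new method: the scandium-bound ester lowers the σ* orbital of the bent, p-rich C2–C8 bond, whose inner lobes are exposed on the convex face, and the s-cis diene should add there in a symmetry-allowed but strongly asynchronous [π4s+σ2s] event in which its nucleophilic CH2 terminus binds C2 first while charge gathers on C8 as a scandium ester enolate. The closest known reaction type is the Lewis-acid-catalysed formal [4π+2σ] cycloaddition of acyl bicyclobutanes with silyl dienol ethers to bicyclo[4.1.1]octanes, which has been run only on bicyclobutanes with free wings, where the ring can turn inside out after rear-side attack. The seven-membered ring closes by 7-endo-trig attack of the C8 enolate carbon on C9 of the methoxy-substituted silyloxyallyl cation, in the manner of a Mukaiyama–Michael addition, and the cyclobutane is simply what is left once the central bond is gone. C2 and C8 are controlled by the C4–C5–C6 tether, since a four-atom bridge can span them only on the face away from it, so that H-2 and the ester end syn to that tether. Regioselectivity (CH2 to C2, CH(OMe) to C8) follows from the ester, which makes C2 the electrophilic bridgehead, whereas face selectivity requires the customary rear-side corridor at C2 to be closed, which C5H2 together with the C4 OTIPS and C6 methyl groups, both turned toward C2, should secure. Acid work-up then cleaves the silyl enol ether of 13 and expels methanol by E1cB elimination to give enone 14.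

**Step 10**
Reactants: 14 tricyclic cycloheptenone
Product: 16 C1-methyl enone (both C1 epimers), via lithium dienolate 15 (not isolated)
Conditions: LDA (1.05 equiv), THF, −78 °C; MeI, −78 to −30 °C
Reagents that add atoms: iodomethane, CI; lithium diisopropylamide, CC(C)[N-]C(C)C.[Li+] (lithium appears in 15 only)
Why: Kinetic enolate alkylation: C8 is quaternary, so the enone has no γ-hydrogen and LDA can only give the cross-conjugated C1 dienolate, which is methylated by SN2; the C1 configuration is irrelevant because step 11 flattens it.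

**Step 11**
Reactants: 16 C1-methyl enone
Product: 17 2-silyloxydiene (C1(CH3)=C11(OTMS)–C10=C9)
Conditions: TMSOTf, Et3N, CH2Cl2, 0 °C
Reagents that add atoms: trimethylsilyl triflate, C[Si](C)(C)OS(=O)(=O)C(F)(F)F
Why: Soft enolisation with a silyl triflate and an amine gives the 2-silyloxydiene regiospecifically, C1–H being the only enolisable position, without touching ester or TIPS ether.

**Step 12**
Reactants: 17 2-silyloxydiene
Product: 18 enone with quaternary C1 (C14 methyl on the C7 side, C15H2OH on the C3 side)
Conditions: Sc(OTf)3 (10 mol %), ligand B (12 mol %; (R,R)-6,6'-bis(1-hydroxy-2,2-dimethylpropyl)-2,2'-bipyridine), aq HCHO (37 %), DME/H2O 9:1, −20 °C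
Reagents that add atoms: formaldehyde, C=O
Why: Catalytic enantioselective Mukaiyama aldol reaction with aqueous formaldehyde (hydroxymethylation of an enol silane): the local mirror plane through C8, C2 and the planar dienol ether leaves the substrate without a facial preference at C1, so the chiral scandium–bipyridine complex should decide and deliver formaldehyde to the C3-side face, which sets the quaternary centre.

**Step 13**
Reactants: 18 hydroxymethyl enone
Product: 20 β-hydroxy ketone (C9–OH on the C3 side), via C9 pinacol boronate 19 (not isolated)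
Conditions: B2pin2, CuCl (5 mol %), NaOt-Bu (6 mol %), ligand C (5.5 mol %; (R)-1-[(S)-2-(diphenylphosphino)ferrocenyl]ethyldicyclohexylphosphine), MeOH (2 equiv), THF, 0 °C; then NaBO3·4H2O, THF/H2O, rt
Reagents that add atoms: sodium perborate, [Na+].[Na+].O[B-]1(O)OO[B-](O)(O)OO1; bis(pinacolato)diboron, CC1(C)OB(OC1(C)C)B1OC(C)(C)C(C)(C)O1 (boron appears in 19 only)
Why: Copper-catalysed enantioselective conjugate borylation followed by stereoretentive perborate oxidation: the boryl-copper species adds only to the enone β-carbon C9, the hindered ester and the free alcohol being tolerated, and since C9 lies in the same local mirror plane the ligand should direct boron to the C3-side face, cis to C15.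

**Step 14**
Reactants: 20 β-hydroxy ketone
Product: 21 triol ester (C11–OH on the C7 side)
Conditions: Me4NBH(OAc)3, MeCN/AcOH 1:1, −30 °C
Reagents that add atoms: none
Why: Evans–Saksena reduction: the triacetoxyborohydride, inert to ketones on its own, is bound by the C9 and C15 hydroxyl groups, which both lie on the C3 side, and hands its hydride to that face of C11, so the new carbinol points to the C7 side, anti to C9–OH and trans to C15.

**Step 15**
Reactants: 21 triol ester
Product: 22 C11/C15 acetonide with free C9–OH
Conditions: Me2C(OMe)2, PPTS (cat.), CH2Cl2, rt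
Reagents that add atoms: 2,2-dimethoxypropane, COC(C)(C)OC
Why: Acid-catalysed transketalisation: only the C11/C15 pair can close an unstrained 1,3-dioxane, the anti C9/C11 pair would need a trans bridge across the ring, so C9–OH alone stays free and the three hydroxyl groups are told apart.

**Step 16**
Reactants: 22 acetonide ester
Product: 23 C9/C12 diol
Conditions: LiAlH4, THF, 0 °C to rt; Rochelle salt work-up
Reagents that add atoms: none
Why: Hydride reduction of the only ester to the neopentyl alcohol C12–OH; acetonide, TIPS ether and all stereocentres are inert to LiAlH4.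

**Step 17**
Reactants: 23 C9/C12 diol
Product: 24 C12 mesylate
Conditions: MsCl (1.1 equiv), Et3N, CH2Cl2, −20 °C
Reagents that add atoms: methanesulfonyl chloride, CS(=O)(=O)Cl
Why: Sulfonylation discriminates the primary C12–OH from the secondary C9–OH, which is flanked by the quaternary C8.

**Step 18**
Reactants: 24 C12 mesylate
Product: 25 C8-methyl alcohol (free C9–OH)
Conditions: LiEt3BH (excess), THF, 0 to 65 °C
Reagents that add atoms: none
Why: SN2 displacement of a neopentyl sulfonate by lithium triethylborohydride turns C12 into the C8 methyl group; a polar method is chosen because a radical or cation at C12 would open or enlarge the cyclobutane, and if the C9 alkoxide first closes an oxetane, hydride should open it at C12 to the same product.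

**Step 19**
Reactants: 25 C8-methyl alcohol; 26 senecioic acid (3-methylbut-2-enoic acid)
Product: 27 C9 senecioate
Conditions: DCC, DMAP, CH2Cl2, rt
Reagents that add atoms: none
Why: Steglich esterification of the only free hydroxyl group; carbodiimide activation avoids the vinylketene pathway by which senecioyl chloride and amine bases give the deconjugated ester.

**Step 20**
Reactants: 27 C9 senecioate
Product: 28 C4 alcohol
Conditions: TBAF, AcOH (1:1), THF, rt to 40 °C
Reagents that add atoms: none
Why: Fluoride-induced desilylation, buffered with acetic acid so that the senecioate is neither cleaved nor moved; the acetonide is inert.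

**Step 21**
Reactants: 28 C4 alcohol
Product: 30 C4-oxo-C5=C6 enone, via saturated C4 ketone 29 (not isolated)
Conditions: IBX (4 equiv), 4-methoxypyridine N-oxide (4 equiv), DMSO, rt to 45 °C
Reagents that add atoms: none
Why: IBX oxidation of the alcohol followed in the same flask by IBX-mediated dehydrogenation of the ketone: C3 is a cyclobutane bridgehead and cannot enolise, so only C5 does, and loss of H-5 and H-6 gives the C5=C6 enone and erases the C4 and C6 stereocentres as planned.

**Step 22**
Reactants: 30 enone acetonide
Product: 31 C11/C15 diol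
Conditions: AcOH/H2O 4:1, 40 °C
Reagents that add atoms: none
Why: Mild aqueous acid hydrolysis of the 1,3-dioxane; enone and senecioate survive, and acyl migration from C9 to C11 is disfavoured by their anti relationship.

**Step 23**
Reactants: 31 C11/C15 diol; 32 angelic acid ((Z)-2-methylbut-2-enoic acid)
Product: 34 C15 angelate with free C11–OH, via angelic 2,4,6-trichlorobenzoic anhydride 33 (not isolated)
Conditions: 2,4,6-trichlorobenzoyl chloride, Et3N, toluene, 80 °C
Reagents that add atoms: 2,4,6-trichlorobenzoyl chloride, O=C(Cl)c1c(Cl)cc(Cl)cc1Cl (its atoms appear in 33 only)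
Why: Esterification through the mixed trichlorobenzoic anhydride (Yamaguchi-type, without nucleophilic catalyst), the protocol that keeps the Z geometry of angelates, acylates the primary C15–OH in preference to the C11–OH, which is secondary and next to the quaternary C1.

**Step 24**
Reactants: 34 C15 angelate
Product: 35 CNP0179010.1
Conditions: Ac2O, pyridine, DMAP (cat.), CH2Cl2, rt
Reagents that add atoms: acetic anhydride, CC(=O)OC(C)=O
Why: DMAP-catalysed acetylation of the last, hindered hydroxyl group completes the target; no stereocentre or double-bond geometry is affected.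

**Compound list**
1 | 4,4-dimethoxycyclohexa-2,5-dien-1-one | COC1(OC)C=CC(=O)C=C1 | starting material
2 | (R)-4,4-dimethoxy-5-methylcyclohex-2-en-1-one | COC1(OC)C=CC(=O)C[C@H]1C | intermediate
3 | (1S,5R)-4,4-dimethoxy-5-methylcyclohex-2-en-1-ol | COC1(OC)C=C[C@@H](O)C[C@H]1C | intermediate
4 | TIPS ether of 3 | COC1(OC)C=C[C@@H](O[Si](C(C)C)(C(C)C)C(C)C)C[C@H]1C | intermediate
5 | (4S,6R)-6-methyl-4-(triisopropylsilyloxy)cyclohex-2-en-1-one | O=C1C=C[C@@H](O[Si](C(C)C)(C(C)C)C(C)C)C[C@H]1C | intermediate
6 | (1S,4S,6R)-6-methyl-4-(triisopropylsilyloxy)cyclohex-2-en-1-ol | O[C@@H]1C=C[C@@H](O[Si](C(C)C)(C(C)C)C(C)C)C[C@H]1C | intermediate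
7 | methyl carbonate of 6 | COC(=O)O[C@@H]1C=C[C@@H](O[Si](C(C)C)(C(C)C)C(C)C)C[C@H]1C | intermediate
8 | methyl acetoacetate | COC(=O)CC(C)=O | starting material
9 | allylated β-keto ester (C8 epimers) | COC(=O)C(C(C)=O)[C@@H]1C=C[C@@H](O[Si](C(C)C)(C(C)C)C(C)C)C[C@H]1C | intermediate
10 | α-cyclohexenyl-α-diazo ester | COC(=O)C(=[N+]=[N-])[C@@H]1C=C[C@@H](O[Si](C(C)C)(C(C)C)C(C)C)C[C@H]1C | intermediate
11 | methyl 5-methyl-3-(triisopropylsilyloxy)tricyclo[4.1.0.0(2,7)]heptane-1-carboxylate | COC(=O)[C@]12[C@@H]3[C@@H](O[Si](C(C)C)(C(C)C)C(C)C)C[C@@H](C)[C@H]1[C@H]23 | intermediate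
12 | Danishefsky's diene | CO/C=C/C(=C)O[Si](C)(C)C | starting material
13 | primary cycloadduct (C9 OMe, either epimer; C10=C11 OTMS) | C1[C@@H]2[C@H]3[C@@H](O[Si](C(C)C)(C(C)C)C(C)C)C[C@@H](C)[C@@H]2[C@@]3(C(=O)OC)C(OC)C=C1O[Si](C)(C)C | intermediate
14 | tricyclic cycloheptenone ester | C1[C@@H]2[C@H]3[C@@H](O[Si](C(C)C)(C(C)C)C(C)C)C[C@@H](C)[C@@H]2[C@@]3(C(=O)OC)C=CC1=O | intermediate
15 | lithium cross-conjugated dienolate of 14 | C=1[C@@H]2[C@H]3[C@@H](O[Si](C(C)C)(C(C)C)C(C)C)C[C@@H](C)[C@@H]2[C@@]3(C(=O)OC)C=CC=1[O-].[Li+] | intermediate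
16 | C1-methyl enone (C1 epimers) | CC1[C@@H]2[C@H]3[C@@H](O[Si](C(C)C)(C(C)C)C(C)C)C[C@@H](C)[C@@H]2[C@@]3(C(=O)OC)C=CC1=O | intermediate
17 | 2-(trimethylsilyloxy)diene | CC=1[C@@H]2[C@H]3[C@@H](O[Si](C(C)C)(C(C)C)C(C)C)C[C@@H](C)[C@@H]2[C@@]3(C(=O)OC)C=CC=1O[Si](C)(C)C | intermediate
18 | C1-methyl-C1-hydroxymethyl enone | OC[C@]1(C)[C@@H]2[C@H]3[C@@H](O[Si](C(C)C)(C(C)C)C(C)C)C[C@@H](C)[C@@H]2[C@@]3(C(=O)OC)C=CC1=O | intermediate
19 | C9 pinacol boronate | OC[C@]1(C)[C@@H]2[C@H]3[C@@H](O[Si](C(C)C)(C(C)C)C(C)C)C[C@@H](C)[C@@H]2[C@@]3(C(=O)OC)[C@H](B4OC(C)(C)C(C)(C)O4)CC1=O | intermediate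
20 | C9-hydroxy C11 ketone | OC[C@]1(C)[C@@H]2[C@H]3[C@@H](O[Si](C(C)C)(C(C)C)C(C)C)C[C@@H](C)[C@@H]2[C@@]3(C(=O)OC)[C@H](O)CC1=O | intermediate
21 | C9, C11, C15 triol ester | OC[C@]1(C)[C@@H]2[C@H]3[C@@H](O[Si](C(C)C)(C(C)C)C(C)C)C[C@@H](C)[C@@H]2[C@@]3(C(=O)OC)[C@H](O)C[C@H]1O | intermediate
22 | C11/C15 acetonide ester | CC1(C)OC[C@]2(C)[C@@H]3[C@H]4[C@@H](O[Si](C(C)C)(C(C)C)C(C)C)C[C@@H](C)[C@@H]3[C@@]4(C(=O)OC)[C@H](O)C[C@H]2O1 | intermediate
23 | C9/C12 diol | CC1(C)OC[C@]2(C)[C@@H]3[C@H]4[C@@H](O[Si](C(C)C)(C(C)C)C(C)C)C[C@@H](C)[C@@H]3[C@@]4(CO)[C@H](O)C[C@H]2O1 | intermediate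
24 | C12 mesylate | CC1(C)OC[C@]2(C)[C@@H]3[C@H]4[C@@H](O[Si](C(C)C)(C(C)C)C(C)C)C[C@@H](C)[C@@H]3[C@@]4(COS(C)(=O)=O)[C@H](O)C[C@H]2O1 | intermediate
25 | C8-methyl C9 alcohol | CC1(C)OC[C@]2(C)[C@@H]3[C@H]4[C@@H](O[Si](C(C)C)(C(C)C)C(C)C)C[C@@H](C)[C@@H]3[C@@]4(C)[C@H](O)C[C@H]2O1 | intermediate
26 | senecioic acid | CC(C)=CC(=O)O | starting material
27 | C9 senecioate | CC1(C)OC[C@]2(C)[C@@H]3[C@H]4[C@@H](O[Si](C(C)C)(C(C)C)C(C)C)C[C@@H](C)[C@@H]3[C@@]4(C)[C@H](OC(=O)C=C(C)C)C[C@H]2O1 | intermediate
28 | C4 alcohol | CC1(C)OC[C@]2(C)[C@@H]3[C@H]4[C@@H](O)C[C@@H](C)[C@@H]3[C@@]4(C)[C@H](OC(=O)C=C(C)C)C[C@H]2O1 | intermediate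
29 | saturated C4 ketone | CC1(C)OC[C@]2(C)[C@@H]3[C@H]4C(=O)C[C@@H](C)[C@@H]3[C@@]4(C)[C@H](OC(=O)C=C(C)C)C[C@H]2O1 | intermediate
30 | C4-oxo-C5=C6 enone acetonide | CC1(C)OC[C@]2(C)[C@@H]3[C@H]4C(=O)C=C(C)[C@@H]3[C@@]4(C)[C@H](OC(=O)C=C(C)C)C[C@H]2O1 | intermediate
31 | C11/C15 diol | OC[C@]1(C)[C@@H]2[C@H]3C(=O)C=C(C)[C@@H]2[C@@]3(C)[C@H](OC(=O)C=C(C)C)C[C@H]1O | intermediate
32 | angelic acid | C/C=C(/C)C(=O)O | starting material
33 | angelic 2,4,6-trichlorobenzoic anhydride | C/C=C(/C)C(=O)OC(=O)c1c(Cl)cc(Cl)cc1Cl | intermediate
34 | C15 angelate, C11–OH free | C/C=C(/C)C(=O)OC[C@]1(C)[C@@H]2[C@H]3C(=O)C=C(C)[C@@H]2[C@@]3(C)[C@H](OC(=O)C=C(C)C)C[C@H]1O | intermediate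
35 | CNP0179010.1 | C/C=C(/C)C(=O)OC[C@]1(C)[C@@H]2[C@H]3C(=O)C=C(C)[C@@H]2[C@@]3(C)[C@H](OC(=O)C=C(C)C)C[C@H]1OC(C)=O | target

Total step count: 24. Longest linear sequence: 24 steps (from 1).

**Steps most likely to fail**

**1. Step 9.**
- **Risk.** The diene may attack C2 along the customary rear-side trajectory on the concave face. That would end in an open-chain cyclobutane that cannot cyclise. The Lewis acid may also isomerise the bicyclobutane or consume the diene before the two meet.
- **Fallback idea (known chemistry, from 11 back to 14).** The two bonds are made separately, and C2 passes through a trigonal radical that can be trapped on the open face.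
- **Opening and formylation.** PhSeLi (PhSeH, n-BuLi, THF, −78 °C) opens the central bond in the established strain-release homo-Michael sense. The ester enolate is formylated in the same flask with 2,2,2-trifluoroethyl formate on the face away from the C4–C6 bridge, giving the seleno aldehyde F1.
- **C1–C2 bond.** Keck allylation (allyltributylstannane, AIBN, benzene, 80 °C) replaces selenium through the C2 radical. Trapping anti to the C4–C6 bridge gives the allyl aldehyde F2.
- **Ring closure.** Wacker–Tsuji oxidation (PdCl2, CuCl, O2, DMF/H2O) gives the keto aldehyde F3. An amine-catalysed intramolecular aldol condensation (pyrrolidine, AcOH) between the C10 methyl group and the non-enolisable C9 aldehyde then closes the seven-membered enone 14.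

**2. Step 8.**
- **Risk.** A 1,2-hydride shift from C7 in the carbenoid, or carbene dimerisation, may outrun the strained cyclopropanation, because the side chain must first become pseudo-axial.
- **Fallback (from 6 back to 11).** This is the gem-dibromocyclopropane/alkyllithium route to bicyclobutyllithiums.
- **Cyclopropane.** Appel chlorination (PPh3, CCl4) with inversion gives the allylic chloride F4, with Cl cis to methyl and silyl ether. Dibromocarbene (CHBr3, 50 % NaOH, BnEt3NCl) adds to the only open face to give the dibromonorcarane F5.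
- **Bicyclobutane.** MeLi (Et2O, −78 °C) effects bromine–lithium exchange and internal displacement of chloride to the bridgehead bromide F6. t-BuLi converts it into the bridgehead lithium compound F7, and methyl chloroformate gives 11.

**3. Step 12.**
- **Risk.** Facial discrimination by the catalyst at C1 may be poor, and the enol silane may hydrolyse in the aqueous medium.
- **Fallback (from 16 back to 18).** The quaternary centre is set by decarboxylative asymmetric allylic alkylation and the allyl group is then cut down.
- **Quaternary centre.** LiHMDS and allyl chloroformate give the allyl dienol carbonate F8. Pd2(dba)3 with (S)-t-Bu-PHOX (toluene, rt) gives the α-allyl-α-methyl enone F9, with allyl on the C3 side.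
- **Cutting down.** RuHCl(CO)(PPh3)3 (toluene, 80 °C) moves the double bond to give the propenyl enone F10. Ozonolysis stopped at the electron-rich alkene (O3, CH2Cl2, −78 °C; Me2S) gives the keto aldehyde F11. LiAlH(Ot-Bu)3 (THF, −78 °C) reduces only the aldehyde, giving 18.

**Further compounds**
F1 | step 9 | seleno aldehyde (C2 SePh, C8 CO2Me and CHO) | c1ccccc1[Se][C@H]2[C@H]3[C@@H](O[Si](C(C)C)(C(C)C)C(C)C)C[C@@H](C)[C@@H]2[C@@]3(C(=O)OC)C=O
F2 | step 9 | allyl aldehyde (C2 allyl anti to the C4–C6 bridge) | C=CC[C@@H]2[C@H]3[C@@H](O[Si](C(C)C)(C(C)C)C(C)C)C[C@@H](C)[C@@H]2[C@@]3(C(=O)OC)C=O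
F3 | step 9 | keto aldehyde (C2 acetonyl, C8 CHO) | CC(=O)C[C@@H]2[C@H]3[C@@H](O[Si](C(C)C)(C(C)C)C(C)C)C[C@@H](C)[C@@H]2[C@@]3(C(=O)OC)C=O
F4 | step 8 | allylic chloride (Cl at C7, cis to CH3 and OTIPS) | Cl[C@H]1C=C[C@@H](O[Si](C(C)C)(C(C)C)C(C)C)C[C@H]1C
F5 | step 8 | 7,7-dibromonorcarane chloride | Cl[C@H]1[C@H]2[C@@H]([C@@H](O[Si](C(C)C)(C(C)C)C(C)C)C[C@H]1C)C2(Br)Br
F6 | step 8 | bridgehead bromide of the tricycloheptane | Br[C@]12[C@@H]3[C@@H](O[Si](C(C)C)(C(C)C)C(C)C)C[C@@H](C)[C@H]1[C@H]23
F7 | step 8 | bridgehead lithium compound | [Li][C@]12[C@@H]3[C@@H](O[Si](C(C)C)(C(C)C)C(C)C)C[C@@H](C)[C@H]1[C@H]23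
F8 | step 12 | allyl dienol carbonate | CC=1[C@@H]2[C@H]3[C@@H](O[Si](C(C)C)(C(C)C)C(C)C)C[C@@H](C)[C@@H]2[C@@]3(C(=O)OC)C=CC=1OC(=O)OCC=C
F9 | step 12 | α-allyl-α-methyl enone | C=CC[C@]1(C)[C@@H]2[C@H]3[C@@H](O[Si](C(C)C)(C(C)C)C(C)C)C[C@@H](C)[C@@H]2[C@@]3(C(=O)OC)C=CC1=O
F10 | step 12 | (E)-propenyl enone | C/C=C/[C@]1(C)[C@@H]2[C@H]3[C@@H](O[Si](C(C)C)(C(C)C)C(C)C)C[C@@H](C)[C@@H]2[C@@]3(C(=O)OC)C=CC1=O
F11 | step 12 | C15 keto aldehyde | O=C[C@]1(C)[C@@H]2[C@H]3[C@@H](O[Si](C(C)C)(C(C)C)C(C)C)C[C@@H](C)[C@@H]2[C@@]3(C(=O)OC)C=CC1=O
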